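## Retrosynthetic overview

- Target ⇐ global hydrogenolysis, decarboxylation and thermodynamic trans-equilibration at C3 of a benzyl α-(3,4-dimethoxybenzyl)-α-carboxylate lactone.
- That lactone ⇐ C-benzylation of an α-benzyloxycarbonyl-β-arylmethyl-γ-butyrolactone with 3,4-dimethoxybenzyl bromide.
- β-Arylmethyl lactone ⇐ light-driven nickel-catalysed ring-opening arylation of a bicyclic cyclopropane lactone with 4-bromo-1,2-bis(benzyloxy)benzene (aryl–CH2 bond, key step).
- Cyclopropane lactone ⇐ (R)-epichlorohydrin + dibenzyl malonate.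
- Ring order: cyclopropane first, then the γ-lactone in the same pot; the cyclopropane is opened later, the lactone is kept; both arenes are bought.

Assumption: C3 of 7 and 8 is a freely epimerising β-dicarbonyl centre and is written without configuration; 6 and 9 are taken as catalogue compounds.

## Route

Step 1
Reactants: 1 (R)-epichlorohydrin; 2 dibenzyl malonate
Product: 5 benzyl (1R,5R)-2-oxo-3-oxabicyclo[3.1.0]hexane-1-carboxylate, via epoxy malonate 3 (not isolated), via cyclopropylmethanol diester 4 (not isolated)
Conditions: NaOCH2Ph (1 M in BnOH, 1.1 equiv), THF, 0 → 65 °C, 16 h; aq. NH4Cl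
Reagents that add atoms: none
Why: Malonate alkylation cascade (epoxide opening at the CH2 terminus, epoxide re-closure with loss of chloride, 3-exo-tet cyclopropanation with inversion at the epichlorohydrin carbon, then lactonisation by the cis alkoxide) in which the bought stereocentre becomes C5 (R), the cis ring fusion fixes C1, and the benzyloxide base matches the ester so nothing scrambles.

Step 2
Reactants: 5 benzyl (1R,5R)-2-oxo-3-oxabicyclo[3.1.0]hexane-1-carboxylate; 6 4-bromo-1,2-bis(benzyloxy)benzene (1.5 equiv)
Product: 8 benzyl (4R)-4-{[3,4-bis(benzyloxy)phenyl]methyl}-2-oxooxolane-3-carboxylate, via iodomethyl lactone 7 (not isolated)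
Conditions: NiBr2·CH3OCH2CH2OCH3 (10 mol%), 4,4'-di-tert-butyl-2,2'-bipyridine (12 mol%), 4CzIPN (2 mol%), MgI2 (30 mol%), Hantzsch ester (diethyl 2,6-dimethyl-1,4-dihydropyridine-3,5-dicarboxylate, 1.5 equiv), NaHCO3 (2 equiv), DMA, blue LEDs (450 nm), 30 °C, Ar, 24 h; aq. NH4Cl
Reagents that add atoms: none
Why: Proposed new method: an iodide-relay, light-driven nickel reductive ring-opening arylation of an acceptor-only cyclopropane, in which MgI2 opens the strained doubly activated ring by SN2 attack of iodide at the unhindered C6 methylene to give the chelated magnesium enolate of 7, photoexcited 4CzIPN (turned over by the Hantzsch ester) reduces divalent nickel to zerovalent nickel that inserts into the C–Br bond of 6, monovalent nickel abstracts iodine from 7, the primary radical is captured by the divalent arylnickel bromide and reductive elimination from trivalent nickel forges the aryl–CH2 bond and returns iodide to the relay, while C5 of 5 (the future C4) is never touched and keeps its configuration; the closest known reaction types are nickel/photoredox cross-electrophile coupling of aryl bromides with primary alkyl halides, nickel-catalysed reductive ring-opening coupling of cyclopropyl ketones and MgI2-mediated opening of cyclopropane-1,1-diesters.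

Step 3
Reactants: 8 benzyl (4R)-4-{[3,4-bis(benzyloxy)phenyl]methyl}-2-oxooxolane-3-carboxylate; 9 3,4-dimethoxybenzyl bromide (1.2 equiv)
Product: 10 benzyl (3S,4R)-4-{[3,4-bis(benzyloxy)phenyl]methyl}-3-[(3,4-dimethoxyphenyl)methyl]-2-oxooxolane-3-carboxylate
Conditions: K2CO3 (2 equiv), DMF, 0 °C → rt, 6 h
Reagents that add atoms: none
Why: C-alkylation of a cyclic malonate-type enolate with a reactive benzylic bromide, the electrophile entering anti to the C4 arylmethyl group (major isomer drawn), although this quaternary centre is re-set in step 4 so the ratio does not matter.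

Step 4
Reactants: 10 benzyl (3S,4R)-4-{[3,4-bis(benzyloxy)phenyl]methyl}-3-[(3,4-dimethoxyphenyl)methyl]-2-oxooxolane-3-carboxylate
Product: 13 (3R,4R)-4-[(3,4-dihydroxyphenyl)methyl]-3-[(3,4-dimethoxyphenyl)methyl]oxolan-2-one, via lactone acid 11 (not isolated), via cis-lactone 12 (not isolated)
Conditions: H2 (1 atm), 10% Pd/C, EtOAc–EtOH, rt; filter under Ar; 1,4-dioxane, 100 °C; then DBU (2 equiv), 60 °C, Ar; 1 M HCl work-up
Reagents that add atoms: none
Why: Hydrogenolysis of the benzyl ester and both benzyl ethers, thermal decarboxylation of the malonic-type acid 11 through its lactone enol (kinetic protonation gives a cis-rich mixture), and DBU-mediated thermodynamic epimerisation at C3, where the epichlorohydrin-derived C4 centre dictates the more stable trans (3R) lactone, typically above 95:5.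

## Compound list

1 | (R)-epichlorohydrin, (2R)-2-(chloromethyl)oxirane | ClC[C@H]1CO1 | starting material
2 | dibenzyl malonate (dibenzyl propanedioate) | O=C(CC(=O)OCc1ccccc1)OCc1ccccc1 | starting material
3 | dibenzyl 2-{[(2R)-oxiran-2-yl]methyl}propanedioate (epoxy malonate) | O=C(OCc1ccccc1)C(C[C@@H]1CO1)C(=O)OCc1ccccc1 | intermediate
4 | dibenzyl (2R)-2-(hydroxymethyl)cyclopropane-1,1-dicarboxylate (present as its alkoxide) | OC[C@@H]1CC1(C(=O)OCc1ccccc1)C(=O)OCc1ccccc1 | intermediate
5 | benzyl (1R,5R)-2-oxo-3-oxabicyclo[3.1.0]hexane-1-carboxylate, cis-fused cyclopropane lactone (same spatial arrangement as the familiar ethyl ester, whose descriptor 1S,5R differs only through CIP priorities) | O=C1OC[C@@H]2C[C@]12C(=O)OCc1ccccc1 | intermediate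
6 | 4-bromo-1,2-bis(benzyloxy)benzene | Brc1ccc(OCc2ccccc2)c(OCc2ccccc2)c1 | starting material
7 | benzyl (4R)-4-(iodomethyl)-2-oxooxolane-3-carboxylate (present as its magnesium enolate; C3 undefined) | O=C(OCc1ccccc1)C1C(=O)OC[C@@H]1CI | intermediate
8 | benzyl (4R)-4-{[3,4-bis(benzyloxy)phenyl]methyl}-2-oxooxolane-3-carboxylate (C3 epimers, mainly trans) | O=C(OCc1ccccc1)C1C(=O)OC[C@@H]1Cc1ccc(OCc2ccccc2)c(OCc2ccccc2)c1 | intermediate
9 | 3,4-dimethoxybenzyl bromide, 4-(bromomethyl)-1,2-dimethoxybenzene | COc1ccc(CBr)cc1OC | starting material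
10 | benzyl (3S,4R)-4-{[3,4-bis(benzyloxy)phenyl]methyl}-3-[(3,4-dimethoxyphenyl)methyl]-2-oxooxolane-3-carboxylate (the two arylmethyl groups trans) | COc1ccc(C[C@@]2(C(=O)OCc3ccccc3)C(=O)OC[C@@H]2Cc2ccc(OCc3ccccc3)c(OCc3ccccc3)c2)cc1OC | intermediate
11 | (3R,4R)-4-[(3,4-dihydroxyphenyl)methyl]-3-[(3,4-dimethoxyphenyl)methyl]-2-oxooxolane-3-carboxylic acid | COc1ccc(C[C@@]2(C(=O)O)C(=O)OC[C@@H]2Cc2ccc(O)c(O)c2)cc1OC | intermediate
12 | (3S,4R)-4-[(3,4-dihydroxyphenyl)methyl]-3-[(3,4-dimethoxyphenyl)methyl]oxolan-2-one (cis epimer) | COc1ccc(C[C@@H]2C(=O)OC[C@@H]2Cc2ccc(O)c(O)c2)cc1OC | intermediate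
13 | (3R,4R)-4-[(3,4-dihydroxyphenyl)methyl]-3-[(3,4-dimethoxyphenyl)methyl]oxolan-2-one (trans) | COc1ccc(C[C@H]2C(=O)OC[C@@H]2Cc2ccc(O)c(O)c2)cc1OC | target

## Step count and risks

Total steps: 4. Longest linear sequence: 4 (1 → 5 → 8 → 10 → 13).

Most likely to fail:

Step 2 (the proposed reaction). The relay may stall at 7, or the primary radical may be reduced to the 4-methyl lactone by hydrogen-atom transfer from the dihydropyridine; the electron-rich aryl bromide may also add slowly to nickel. The fallback uses known organometallic chemistry and sets out from 5. Aryl bromide 6 is converted with Mg turnings in THF at 40 °C into [3,4-bis(benzyloxy)phenyl]magnesium bromide F1, which is added to 5 with CuI (10 mol%) in THF at −40 → −20 °C. The aryl cuprate opens the cyclopropane at C6 by SN2-type homoconjugate addition, as ethylmagnesium bromide does on the corresponding ethyl ester, and aqueous NH4Cl brings the route back at 8.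

Step 4. The cis-to-trans equilibration may be incomplete, or the free catechol may suffer under DBU if oxygen is not rigorously excluded. The fallback sets out from 8 and fixes C3 kinetically before any phenol is unmasked. Krapcho-type removal of the ester (LiCl, wet DMSO, 140 °C) gives (4R)-4-{[3,4-bis(benzyloxy)phenyl]methyl}oxolan-2-one F2. Its lithium enolate (LiN(SiMe3)2, THF, −78 °C) is alkylated by 9 anti to the C4 substituent to give (3R,4R)-4-{[3,4-bis(benzyloxy)phenyl]methyl}-3-[(3,4-dimethoxyphenyl)methyl]oxolan-2-one F3, the standard trans-selective lignan alkylation. Neutral hydrogenolysis (H2, Pd/C, EtOAc) then comes back at 13.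

Step 1. With benzyloxide in a less protic medium, direct displacement of chloride (which leads to the enantiomer) could erode the enantiomeric purity, and removal of benzyl alcohol may cost yield. The fallback sets out from 1 and installs the benzyl ester after ring construction. The standard condensation with diethyl malonate (NaOC2H5, EtOH, reflux) gives ethyl (1S,5R)-2-oxo-3-oxabicyclo[3.1.0]hexane-1-carboxylate F4. Saponification with aqueous NaOH followed by HCl, which re-closes the lactone, gives (1S,5R)-2-oxo-3-oxabicyclo[3.1.0]hexane-1-carboxylic acid F5. O-Benzylation of the acid (benzyl bromide, K2CO3, DMF, rt) comes back at 5.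

Further compounds
F1 | step 2 | [3,4-bis(benzyloxy)phenyl]magnesium bromide | Br[Mg]c1ccc(OCc2ccccc2)c(OCc2ccccc2)c1
F2 | step 4 | (4R)-4-{[3,4-bis(benzyloxy)phenyl]methyl}oxolan-2-one | O=C1OC[C@@H](C1)Cc1ccc(OCc2ccccc2)c(OCc2ccccc2)c1
F3 | step 4 | (3R,4R)-4-{[3,4-bis(benzyloxy)phenyl]methyl}-3-[(3,4-dimethoxyphenyl)methyl]oxolan-2-one | COc1ccc(C[C@H]2C(=O)OC[C@@H]2Cc2ccc(OCc3ccccc3)c(OCc3ccccc3)c2)cc1OC
F4 | step 1 | ethyl (1S,5R)-2-oxo-3-oxabicyclo[3.1.0]hexane-1-carboxylate | O=C1OC[C@@H]2C[C@]12C(=O)OCC
F5 | step 1 | (1S,5R)-2-oxo-3-oxabicyclo[3.1.0]hexane-1-carboxylic acid | O=C1OC[C@@H]2C[C@]12C(=O)O
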